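**Plan**
- **Cuts:** after removal of the masking groups (two O-benzyl groups and the C5 O-methyl group), ring C is opened at O1–C2. The open chain is then cut at O1–C8a and C4–C4a in one operation, and the remaining three-carbon acid is cut at C2–C3.
- **Enabling feature:** on ring A, O1 (on C8a) and the ketone carbon C4 (on C4a) are ortho neighbours, and C4a has the C5 oxygen on its other side. A triple bond C4a≡C8a is therefore a 3-alkoxyaryne that accepts an oxygen nucleophile at C8a and develops its carbanion at C4a.
- **Forward:** an aldol reaction between the ring B aldehyde and a methoxyacetyl imide joins C2–C3 and leads to the acid. Ring A comes complete from syringaldehyde as a 2-silylaryl triflate. Aryne insertion into the acyl–O bond of the acid joins the halves without closing a ring, and ring C closes last at O1–C2.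
- **Stereochemistry:** an Evans syn aldol with the (R)-4-benzyl auxiliary sets C3 (R, final) and C2 (S, epimeric). The SN2 (Mitsunobu) closure inverts C2 to R and gives the 2,3-trans ring.
- **End game:** chelation-directed cleavage of the C5 methyl ether, then hydrogenolysis.

Key step: step 10

Remark: chroman-4-one numbering (O1, C2, C3, C4, C4a, C5 to C8, C8a; ring A benzo, ring B 2-aryl, ring C pyranone) is applied to open-chain precursors as well; the target SMILES is read as (2R,3R), that is 2,3-trans.

**Step 1**
Reactants: 1 syringaldehyde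
Product: 2 4-(benzyloxy)-3,5-dimethoxybenzaldehyde
Conditions: BnBr, K2CO3, DMF, 60 °C
Reagents that add atoms: benzyl bromide, BrCc1ccccc1
Why: Williamson etherification of the only acidic OH, in which the flanked phenoxide still alkylates readily with a reactive benzylic bromide in a dipolar aprotic solvent.

**Step 2**
Reactants: 2 4-(benzyloxy)-3,5-dimethoxybenzaldehyde
Product: 4 4-(benzyloxy)-3,5-dimethoxyphenol, via aryl formate 3 (not isolated)
Conditions: mCPBA, CH2Cl2, 0 °C → rt; aq. NaHCO3 wash; then K2CO3 (cat.), MeOH, rt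
Reagents that add atoms: mCPBA, OOC(=O)c1cccc(Cl)c1
Why: Baeyer–Villiger (Dakin-type) oxidation, in which the electron-rich aryl group migrates in preference to hydride, followed by base-catalysed methanolysis of formate 3, should give a phenol whose two ortho positions are equivalent by symmetry.

**Step 3**
Reactants: 4 4-(benzyloxy)-3,5-dimethoxyphenol
Product: 5 4-(benzyloxy)-2-bromo-3,5-dimethoxyphenol
Conditions: NBS (1.0 equiv), CH2Cl2, −78 → 0 °C, dark
Reagents that add atoms: N-bromosuccinimide, O=C1CCC(=O)N1Br
Why: Electrophilic aromatic bromination of a phenol whose para position is blocked and whose two ortho positions are homotopic, so that one equivalent of NBS at low temperature can give only one monobromide.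

**Step 4**
Reactants: 5 4-(benzyloxy)-2-bromo-3,5-dimethoxyphenol
Product: 8 4-(benzyloxy)-3,5-dimethoxy-2-(trimethylsilyl)phenyl trifluoromethanesulfonate, via aryl silyl ether 6 (not isolated), via lithium silylphenoxide 7 (not isolated)
Conditions: HMDS, THF, 70 °C, then evaporate; n-BuLi, THF, −78 °C; Tf2O, −78 → 0 °C
Reagents that add atoms: hexamethyldisilazane, C[Si](C)(C)N[Si](C)(C)C; triflic anhydride, O=S(=O)(C(F)(F)F)OS(=O)(=O)C(F)(F)F; n-butyllithium, [Li]CCCC (lithium of 7 only)
Why: O-Silylation, bromine–lithium exchange and retro-Brook (1,3 O-to-C) silyl migration put silicon exactly where bromine stood, and the freed phenoxide 7 is trapped by Tf2O, which is the standard entry to 2-silylaryl triflates.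

**Step 5**
Reactants: 9 3-hydroxy-4,5-dimethoxybenzaldehyde
Product: 10 3-(benzyloxy)-4,5-dimethoxybenzaldehyde
Conditions: BnBr, K2CO3, DMF, 60 °C
Reagents that add atoms: benzyl bromide, BrCc1ccccc1
Why: Williamson etherification of the single phenol, which masks the later 3'-OH as a group that falls in the final hydrogenolysis.

**Step 6**
Reactants: 11 (R)-4-benzyloxazolidin-2-one, 12 methoxyacetyl chloride
Product: 14 (R)-4-benzyl-3-(2-methoxyacetyl)oxazolidin-2-one, via lithium oxazolidinide 13 (not isolated)
Conditions: n-BuLi, THF, −78 °C; then 12, −78 → 0 °C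
Reagents that add atoms: n-butyllithium, [Li]CCCC (lithium of 13 only)
Why: N-Acylation of the lithiated oxazolidinone 13 by an acid chloride, the standard loading of an Evans auxiliary.

**Step 7**
Reactants: 14 (R)-4-benzyl-3-(2-methoxyacetyl)oxazolidin-2-one, 10 3-(benzyloxy)-4,5-dimethoxybenzaldehyde
Product: 17 (R)-4-benzyl-3-{(2R,3S)-3-[3-(benzyloxy)-4,5-dimethoxyphenyl]-3-hydroxy-2-methoxypropanoyl}oxazolidin-2-one, via boron enolate 15 (not isolated), via boron aldolate 16 (not isolated)
Conditions: Bu2BOTf, Et3N, CH2Cl2, −78 → 0 °C; 10, −78 → 0 °C; then pH 7 buffer, MeOH, 30% H2O2, 0 °C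
Reagents that add atoms: di-n-butylboron triflate, CCCCB(CCCC)OS(=O)(=O)C(F)(F)F (boron and butyl groups of 15 and 16 only)
Why: Evans syn aldol, in which soft enolisation gives the (Z)-boron enolate 15 and a closed Zimmerman–Traxler chair with the auxiliary carbonyl turned away lets the aldehyde meet the enolate face opposite the benzyl group of the (R)-auxiliary, setting the (2R,3S)-syn pair, that is C3 in its final and C2 in its epimeric configuration.

**Step 8**
Reactants: 17 the syn aldol adduct
Product: 18 (R)-4-benzyl-3-{(2R,3S)-3-[3-(benzyloxy)-4,5-dimethoxyphenyl]-2-methoxy-3-(methoxymethoxy)propanoyl}oxazolidin-2-one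
Conditions: MOMCl, i-Pr2NEt, Bu4NI (cat.), CH2Cl2, 0 °C → rt
Reagents that add atoms: chloromethyl methyl ether, COCCl
Why: Acetal protection by O-alkylation with a very reactive chloromethyl ether under amine base is too mild for retro-aldol cleavage, and the MOM ether is chosen because it resists hot fluoride and its alkoxide is a poor leaving group for beta-elimination.

**Step 9**
Reactants: 18 the MOM-protected imide
Product: 20 (2R,3S)-3-[3-(benzyloxy)-4,5-dimethoxyphenyl]-2-methoxy-3-(methoxymethoxy)propanoic acid, via lithium peroxycarboxylate 19 (not isolated)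
Conditions: LiOH, 30% H2O2, THF–H2O, 0 °C; aq. Na2SO3; 1 M HCl to pH 3
Reagents that add atoms: hydrogen peroxide, OO; lithium hydroxide, [Li+].[OH-] (lithium of 19 only)
Why: Hydroperoxide cleavage of an N-acyloxazolidinone, in which the small alpha-effect nucleophile attacks the exocyclic carbonyl selectively at 0 °C without epimerising the alpha carbon, sulfite reduces 19 to the carboxylate and the auxiliary is recovered.

**Step 10**
Reactants: 8 4-(benzyloxy)-3,5-dimethoxy-2-(trimethylsilyl)phenyl trifluoromethanesulfonate, 20 (2R,3S)-3-[3-(benzyloxy)-4,5-dimethoxyphenyl]-2-methoxy-3-(methoxymethoxy)propanoic acid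
Product: 23 (2R,3S)-1-[3-(benzyloxy)-6-hydroxy-2,4-dimethoxyphenyl]-3-[3-(benzyloxy)-4,5-dimethoxyphenyl]-2-methoxy-3-(methoxymethoxy)propan-1-one, via ring A aryne 21 (not isolated), via aryl anion 22 (not isolated)
Conditions: 8 (1.5 equiv), CsF (4 equiv), THF (0.05 M), sealed tube, 125 °C
Reagents that add atoms: cesium fluoride, [Cs+].[F-] (cesium of 22 only)
Why: Fluoride strips the silyl group of 8, triflate leaves and aryne 21 (triple bond C4a≡C8a) is fed in slowly because CsF is barely soluble in THF; the carboxylate of 20 adds to C8a and leaves aryl anion 22 with its charge on C4a. This carbanion sits ortho to the ester it has just made and attacks the ester carbonyl through a four-membered alkoxide, whose collapse cuts the acyl–oxygen bond, so that O1–C8a and C4–C4a are both formed and the phenoxide ends up with the proton of the acid. The closest known reaction type is the intermolecular C–O insertion of arynes into simple carboxylic acids with CsF in hot THF, which gives ortho-hydroxyaryl ketones and is in essence an aryne-triggered anionic Fries shift. No ring closes and no stereocentre is created, the two stereocentres of 20 being only carried along. The regioselectivity needed (oxygen at C8a, acyl at C4a) is secured by the C5 methoxy group, which distorts the aryne so that the remote carbon C8a is the electrophilic one and stabilises the charge at the adjacent C4a inductively, and the chemoselectivity needed (acyl shift before protonation of 22) is served by an aprotic solvent, high dilution and heat, which favour the unimolecular step, and by the alpha-methoxy group, which makes the ester carbonyl more electrophilic. Epimerisation at C3 and beta-elimination should stay slow because the ketone is born as a chelated ortho-phenol(ate), a vinylogous carboxylate of low alpha-acidity, and because the MOM alkoxide is a poor leaving group.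

**Step 11**
Reactants: 23 the MOM-protected ortho-hydroxyaryl ketone
Product: 24 (2R,3S)-1-[3-(benzyloxy)-6-hydroxy-2,4-dimethoxyphenyl]-3-[3-(benzyloxy)-4,5-dimethoxyphenyl]-3-hydroxy-2-methoxypropan-1-one
Conditions: conc. HCl (cat.), MeOH–THF, 40 °C
Reagents that add atoms: none
Why: Acid-catalysed acetal exchange (transacetalisation to dimethoxymethane) frees the alcohol, while the benzylic C–O bond should hold because its cation would sit next to the electron-withdrawing alpha-methoxy ketone and the para methoxy group of ring B is twisted out of conjugation by its two ortho neighbours.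

**Step 12**
Reactants: 24 the syn beta-hydroxy ketone
Product: 26 (2R,3R)-6-(benzyloxy)-2-[3-(benzyloxy)-4,5-dimethoxyphenyl]-3,5,7-trimethoxychroman-4-one, via oxyphosphonium phenoxide 25 (not isolated)
Conditions: PPh3, DIAD, THF (0.02 M), 0 °C → rt
Reagents that add atoms: triphenylphosphine, c1ccc(cc1)P(c1ccccc1)c1ccccc1 (stays only in 25)
Why: Intramolecular Mitsunobu etherification, a known closure of 2'-hydroxy-beta-hydroxydihydrochalcones, in which the chelated phenol is acidic enough to protonate the betaine and its phenoxide displaces the oxyphosphonium group of 25 in a 6-exo-tet SN2 step with inversion at C2 (S to R), placing aryl and methoxy groups trans-diequatorial.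

**Step 13**
Reactants: 26 the 5-O-methyl flavanone
Product: 28 (2R,3R)-6-(benzyloxy)-2-[3-(benzyloxy)-4,5-dimethoxyphenyl]-5-hydroxy-3,7-dimethoxychroman-4-one, via dichloroboron chelate 27 (not isolated)
Conditions: BCl3 (1.5 equiv), CH2Cl2, −78 → 0 °C; then H2O
Reagents that add atoms: boron trichloride, ClB(Cl)Cl (stays only in 27)
Why: Chelation-directed aryl methyl ether cleavage, in which BCl3 is held between the C4 carbonyl and the peri C5 methoxy oxygen in a six-membered chelate and chloride removes only that methyl group, while loss of the neighbouring C6 benzyl group, should it occur, only anticipates step 14.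

**Step 14**
Reactants: 28 the 5-hydroxy dibenzyl ether
Product: 29 (2R,3R)-5,6-dihydroxy-2-(3-hydroxy-4,5-dimethoxyphenyl)-3,7-dimethoxychroman-4-one (CNP0075601.1)
Conditions: H2 (1 atm), 10% Pd/C, EtOAc–MeOH, rt; work-up under argon
Reagents that add atoms: none
Why: Catalytic hydrogenolysis of the two aryl benzyl ethers at one atmosphere, conditions under which the cyclic C2–O1 bond and the hydrogen-bonded C4 ketone of flavanones normally survive, touches neither stereocentre.

**Compound list**
1 | syringaldehyde (4-hydroxy-3,5-dimethoxybenzaldehyde) | COc1cc(C=O)cc(OC)c1O | starting material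
2 | 4-(benzyloxy)-3,5-dimethoxybenzaldehyde | COc1cc(C=O)cc(OC)c1OCc1ccccc1 | intermediate
3 | 4-(benzyloxy)-3,5-dimethoxyphenyl formate | COc1cc(OC=O)cc(OC)c1OCc1ccccc1 | intermediate (not isolated)
4 | 4-(benzyloxy)-3,5-dimethoxyphenol | COc1cc(O)cc(OC)c1OCc1ccccc1 | intermediate
5 | 4-(benzyloxy)-2-bromo-3,5-dimethoxyphenol | COc1cc(O)c(Br)c(OC)c1OCc1ccccc1 | intermediate
6 | [4-(benzyloxy)-2-bromo-3,5-dimethoxyphenoxy]trimethylsilane | COc1cc(O[Si](C)(C)C)c(Br)c(OC)c1OCc1ccccc1 | intermediate (not isolated)
7 | lithium 4-(benzyloxy)-3,5-dimethoxy-2-(trimethylsilyl)phenoxide | [Li+].COc1cc([O-])c([Si](C)(C)C)c(OC)c1OCc1ccccc1 | intermediate (not isolated)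
8 | 4-(benzyloxy)-3,5-dimethoxy-2-(trimethylsilyl)phenyl trifluoromethanesulfonate | COc1cc(OS(=O)(=O)C(F)(F)F)c([Si](C)(C)C)c(OC)c1OCc1ccccc1 | intermediate
9 | 3-hydroxy-4,5-dimethoxybenzaldehyde | COc1cc(C=O)cc(O)c1OC | starting material
10 | 3-(benzyloxy)-4,5-dimethoxybenzaldehyde | COc1cc(C=O)cc(OCc2ccccc2)c1OC | intermediate
11 | (R)-4-benzyloxazolidin-2-one | O=C1N[C@H](Cc2ccccc2)CO1 | starting material
12 | methoxyacetyl chloride | COCC(Cl)=O | starting material
13 | lithium salt (N-lithio form) of (R)-4-benzyloxazolidin-2-one | [Li+].O=C1[N-][C@H](Cc2ccccc2)CO1 | intermediate (not isolated)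
14 | (R)-4-benzyl-3-(2-methoxyacetyl)oxazolidin-2-one | COCC(=O)N1[C@H](Cc2ccccc2)COC1=O | intermediate
15 | di-n-butylboron (Z)-enolate of 14 (OMe and OB cis on the double bond) | CO/C=C(\OB(CCCC)CCCC)N1[C@H](Cc2ccccc2)COC1=O | intermediate (not isolated)
16 | di-n-butylboron aldolate of 17 (O-BBu2 on the benzylic oxygen) | O=C(N1[C@H](Cc2ccccc2)COC1=O)[C@H](OC)[C@H](c1cc(OCc2ccccc2)c(OC)c(OC)c1)OB(CCCC)CCCC | intermediate (not isolated)
17 | (R)-4-benzyl-3-{(2R,3S)-3-[3-(benzyloxy)-4,5-dimethoxyphenyl]-3-hydroxy-2-methoxypropanoyl}oxazolidin-2-one | O=C(N1[C@H](Cc2ccccc2)COC1=O)[C@H](OC)[C@H](c1cc(OCc2ccccc2)c(OC)c(OC)c1)O | intermediate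
18 | (R)-4-benzyl-3-{(2R,3S)-3-[3-(benzyloxy)-4,5-dimethoxyphenyl]-2-methoxy-3-(methoxymethoxy)propanoyl}oxazolidin-2-one | O=C(N1[C@H](Cc2ccccc2)COC1=O)[C@H](OC)[C@H](c1cc(OCc2ccccc2)c(OC)c(OC)c1)OCOC | intermediate
19 | lithium (2R,3S)-3-[3-(benzyloxy)-4,5-dimethoxyphenyl]-2-methoxy-3-(methoxymethoxy)propaneperoxoate | [Li+].[O-]OC(=O)[C@H](OC)[C@H](c1cc(OCc2ccccc2)c(OC)c(OC)c1)OCOC | intermediate (not isolated)
20 | (2R,3S)-3-[3-(benzyloxy)-4,5-dimethoxyphenyl]-2-methoxy-3-(methoxymethoxy)propanoic acid | OC(=O)[C@H](OC)[C@H](c1cc(OCc2ccccc2)c(OC)c(OC)c1)OCOC | intermediate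
21 | 4-(benzyloxy)-3,5-dimethoxybenzyne (1,2-didehydrobenzene, triple bond C4a≡C8a) | COC1=C(OCc2ccccc2)C(OC)=CC#C1 | intermediate (not isolated)
22 | cesium salt of the O-aryl ester of 20 carrying the carbanion at C4a, between the ester oxygen-bearing carbon and the C5 methoxy carbon | [Cs+].COc1cc(OC(=O)[C@H](OC)[C@H](c2cc(OCc3ccccc3)c(OC)c(OC)c2)OCOC)[c-]c(OC)c1OCc1ccccc1 | intermediate (not isolated)
23 | (2R,3S)-1-[3-(benzyloxy)-6-hydroxy-2,4-dimethoxyphenyl]-3-[3-(benzyloxy)-4,5-dimethoxyphenyl]-2-methoxy-3-(methoxymethoxy)propan-1-one | COc1cc(O)c(C(=O)[C@H](OC)[C@H](c2cc(OCc3ccccc3)c(OC)c(OC)c2)OCOC)c(OC)c1OCc1ccccc1 | intermediate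
24 | (2R,3S)-1-[3-(benzyloxy)-6-hydroxy-2,4-dimethoxyphenyl]-3-[3-(benzyloxy)-4,5-dimethoxyphenyl]-3-hydroxy-2-methoxypropan-1-one | COc1cc(O)c(C(=O)[C@H](OC)[C@H](c2cc(OCc3ccccc3)c(OC)c(OC)c2)O)c(OC)c1OCc1ccccc1 | intermediate
25 | zwitterion of 24: benzylic O-triphenylphosphonium, ring A phenoxide | COc1cc([O-])c(C(=O)[C@H](OC)[C@H](c2cc(OCc3ccccc3)c(OC)c(OC)c2)O[P+](c2ccccc2)(c2ccccc2)c2ccccc2)c(OC)c1OCc1ccccc1 | intermediate (not isolated)
26 | (2R,3R)-6-(benzyloxy)-2-[3-(benzyloxy)-4,5-dimethoxyphenyl]-3,5,7-trimethoxychroman-4-one | COc1cc2c(c(OC)c1OCc1ccccc1)C(=O)[C@H](OC)[C@@H](c1cc(OCc3ccccc3)c(OC)c(OC)c1)O2 | intermediate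
27 | 5-O-dichloroboryl derivative of 28 (boron chelated by the C4 carbonyl) | COc1cc2c(c(OB(Cl)Cl)c1OCc1ccccc1)C(=O)[C@H](OC)[C@@H](c1cc(OCc3ccccc3)c(OC)c(OC)c1)O2 | intermediate (not isolated)
28 | (2R,3R)-6-(benzyloxy)-2-[3-(benzyloxy)-4,5-dimethoxyphenyl]-5-hydroxy-3,7-dimethoxychroman-4-one | COc1cc2c(c(O)c1OCc1ccccc1)C(=O)[C@H](OC)[C@@H](c1cc(OCc3ccccc3)c(OC)c(OC)c1)O2 | intermediate
29 | (2R,3R)-5,6-dihydroxy-2-(3-hydroxy-4,5-dimethoxyphenyl)-3,7-dimethoxychroman-4-one (CNP0075601.1) | COc1cc2c(c(O)c1O)C(=O)[C@H](OC)[C@@H](c1cc(O)c(OC)c(OC)c1)O2 | target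

**Total step count:** 14.
**Longest linear sequence:** 9 steps (steps 1–4 then 10–14; the acid branch is equally long through step 5 or 6, then 7–9 and 10–14).

**Steps most likely to fail**

**Step 10.**
- What may go wrong:
  - protonation of the aryl anion, by the medium or by an internal shift of the alpha proton, may outrun the acyl transfer;
  - the freed phenol may be arylated by a second aryne;
  - long heating with fluoride may erode the configuration next to the new ketone.
- Fallback: the same C4a carbanion is generated at low temperature without an aryne, setting out from bromophenol 5 and acid 20.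
  - Esterification (EDC·HCl, DMAP, CH2Cl2, 0 °C) gives 4-(benzyloxy)-2-bromo-3,5-dimethoxyphenyl (2R,3S)-3-[3-(benzyloxy)-4,5-dimethoxyphenyl]-2-methoxy-3-(methoxymethoxy)propanoate F1.
  - Bromine–lithium exchange (n-BuLi, THF, −95 °C) then sets off an anionic ortho-Fries (O-to-C acyl) shift.
  - After a proton quench the route is rejoined at ketone 23.

**Step 12.**
- What may go wrong:
  - ionisation of the activated benzylic oxygen may cost part of the inversion;
  - dehydration toward the conjugated enone may compete.
- A loss of inversion is not repaired with base, because epimerisation at C3 would feed the enantiomeric series.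
- Fallback: the SN2 logic is given up and C3 becomes the controlling element, setting out from alcohol 24.
  - A catalytic Brønsted acid (p-TsOH·H2O, (CF3)2CHOH, rt) forms the benzylic cation, which the C8a phenol captures.
  - The closure is reversible under these conditions and should drain to the diequatorial 2,3-trans ring. Its C2 is R because C3 is untouched.
  - This is the acid cyclodehydration known from the closure of 1,3-diarylpropane-1,2-diols to flavan-3-ols.
  - The route is rejoined at 26, and no new compound is made (F0).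

**Step 4.**
- What may go wrong:
  - incomplete O-to-C silyl migration;
  - proton capture by the crowded aryllithium;
  - metalation of the benzyl ether methylene;
  - sluggish triflation of the flanked phenoxide.
- Fallback: directed ortho-metalation replaces halogen–metal exchange, setting out from phenol 4 and thereby also bypassing step 3.
  - Isopropyl isocyanate with Et3N (cat.) in CH2Cl2 gives 4-(benzyloxy)-3,5-dimethoxyphenyl isopropylcarbamate F2.
  - Temporary N-silylation and lithiation between the carbamate and a methoxy group (TBSOTf, TMEDA, Et2O, 0 °C → rt; n-BuLi, −78 °C; TMSCl; aq. NaHSO4) gives 4-(benzyloxy)-3,5-dimethoxy-2-(trimethylsilyl)phenyl isopropylcarbamate F3.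
  - Carbamate cleavage and triflation in one flask (Et2NH, DBU, MeCN, 40 °C; then PhNTf2) rejoin the route at silyl triflate 8.

**Further compounds**
F1 | step 10 | 4-(benzyloxy)-2-bromo-3,5-dimethoxyphenyl (2R,3S)-3-[3-(benzyloxy)-4,5-dimethoxyphenyl]-2-methoxy-3-(methoxymethoxy)propanoate | COc1cc(OC(=O)[C@H](OC)[C@H](c2cc(OCc3ccccc3)c(OC)c(OC)c2)OCOC)c(Br)c(OC)c1OCc1ccccc1
F0 | step 12 | none | none
F2 | step 4 | 4-(benzyloxy)-3,5-dimethoxyphenyl isopropylcarbamate | COc1cc(OC(=O)NC(C)C)cc(OC)c1OCc1ccccc1
F3 | step 4 | 4-(benzyloxy)-3,5-dimethoxy-2-(trimethylsilyl)phenyl isopropylcarbamate | COc1cc(OC(=O)NC(C)C)c([Si](C)(C)C)c(OC)c1OCc1ccccc1
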